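**Retrosynthetic overview**
- The target is traced back to a drimane ester with a C6 dienol silyl ether (rings A and B complete). The forward end game is ester reduction, Mitsunobu etherification with umbelliferone, unmasking and α-face reduction of the C6 ketone, acetylation and desilylation.
- Key disconnection: C5–C10 together with C8–C9, an intramolecular Diels–Alder reaction of an acyclic 2-silyloxy vinylallene (C12=C8=C7–C6(OSi)=C5) with a tethered (E)-β-methyl enoate (C10=C9–C11). No ring exists before this step.
- Enabling feature: in ring B the oxygen at C6 and the exocyclic methylene C8=C12 flank C7, and C9 carries the oxidised carbon C11, so ring B is a masked [4+2] adduct. Ring A (C1–C4) is only a four-carbon tether between C5 and C10, and its single stereocentre C3 steers the cyclisation.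
- The acyclic precursor comes from methyl geranate (C1, C2, C9, C10, C11, C10 methyl) by ozonolysis, Brown reverse prenylation (sets C3; brings C4 with both methyls, C5, C6), hydroboration/oxidation, and propargylation/oxidation/isomerisation (C7, C8, C12).
- Order of ring formation: rings A and B together in step 8; the coumarin is brought in intact.

Key step: step 8

Remark: methyl geranate is taken as the commercial (2E)-isomer; bicyclic compounds are named with drimane numbering (ring A = C1–C5 and C10, ring B = C5–C10, C11 on C9, C12 on C8, β = face of the C10 methyl); TBS = tert-butyldimethylsilyl.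

**Step 1**
Reactants: 1 methyl geranate [methyl (2E)-3,7-dimethylocta-2,6-dienoate]
Product: 3 methyl (2E)-3-methyl-6-oxohex-2-enoate, via secondary ozonide 2 (not isolated)
Conditions: O3 (1.0 equiv), CH2Cl2, −78 °C; then Me2S, −78 °C → rt
Reagents that add atoms: ozone, O=[O+][O-]
Why: Ozonolysis (Criegee mechanism) with reductive work-up should cleave only the electron-rich trisubstituted C6=C7 alkene, the ester-conjugated C2=C3 alkene being much less reactive toward ozone; no stereocentre is formed.

**Step 2**
Reactants: 3 methyl (2E)-3-methyl-6-oxohex-2-enoate; 4 3-methylbuta-1,2-diene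
Product: 7 methyl (2E,6S)-6-hydroxy-3,7,7-trimethylnona-2,8-dienoate, via prenyldiisopinocampheylborane 5 (not isolated), via diisopinocampheylborinate 6 (not isolated)
Conditions: (+)-Ipc2BH [from (−)-α-pinene], 4, THF, −25 °C; then 3, −78 °C; then NaBO3·4H2O, H2O, rt
Reagents that add atoms: none
Why: Hydroboration of the allene gives the prenylborane, which adds to the aldehyde through a chair-like six-membered transition state with allylic transposition (Brown asymmetric reverse prenylation), creating the gem-dimethyl quaternary carbon and, under control of the (−)-α-pinene-derived isopinocampheyl groups, attacking the Re face to set the (S)-carbinol that becomes C3.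

**Step 3**
Reactants: 7 methyl (2E,6S)-6-hydroxy-3,7,7-trimethylnona-2,8-dienoate
Product: 8 methyl (2E,6S)-6-[(tert-butyldimethylsilyl)oxy]-3,7,7-trimethylnona-2,8-dienoate
Conditions: TBSOTf, 2,6-lutidine, CH2Cl2, 0 °C
Reagents that add atoms: tert-butyldimethylsilyl trifluoromethanesulfonate, CC(C)(C)[Si](C)(C)OS(=O)(=O)C(F)(F)F
Why: Silyl ether protection of the hindered secondary alcohol next to the quaternary carbon needs the silyl triflate and leaves the stereocentre untouched.

**Step 4**
Reactants: 8 methyl (2E,6S)-6-[(tert-butyldimethylsilyl)oxy]-3,7,7-trimethylnona-2,8-dienoate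
Product: 10 methyl (2E,6S)-6-[(tert-butyldimethylsilyl)oxy]-9-hydroxy-3,7,7-trimethylnon-2-enoate, via B-alkyl-9-BBN adduct 9 (not isolated)
Conditions: 9-BBN, THF, 0 °C → rt; then NaBO3·4H2O, H2O, rt
Reagents that add atoms: sodium perborate (NaBO3·4H2O), [Na+].[O-]OB=O
Why: Anti-Markovnikov hydroboration–oxidation with the bulky 9-BBN should be selective for the monosubstituted vinyl group over the trisubstituted enoate, and perborate oxidation spares the ester.

**Step 5**
Reactants: 10 methyl (2E,6S)-6-[(tert-butyldimethylsilyl)oxy]-9-hydroxy-3,7,7-trimethylnon-2-enoate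
Product: 11 methyl (2E,6S)-6-[(tert-butyldimethylsilyl)oxy]-3,7,7-trimethyl-9-oxonon-2-enoate
Conditions: Dess–Martin periodinane, CH2Cl2, 0 °C → rt
Reagents that add atoms: none
Why: Dess–Martin oxidation converts the primary alcohol into the aldehyde under near-neutral conditions that leave the silyl ether and the enoate intact.

**Step 6**
Reactants: 11 methyl (2E,6S)-6-[(tert-butyldimethylsilyl)oxy]-3,7,7-trimethyl-9-oxonon-2-enoate; 12 propargyl bromide
Product: 14 methyl (2E,6S)-6-[(tert-butyldimethylsilyl)oxy]-9-hydroxy-3,7,7-trimethyldodec-2-en-11-ynoate (both C9 epimers), via allenylzinc bromide 13 (not isolated)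
Conditions: Zn dust, THF, 0 °C → rt; aq. NH4Cl
Reagents that add atoms: none
Why: Barbier-type propargylation, in which the allenylzinc species adds to the aldehyde through an SE2' transition state; the new carbinol centre forms unselectively, which is irrelevant because it is oxidised in step 7.

**Step 7**
Reactants: 14 methyl (2E,6S)-6-[(tert-butyldimethylsilyl)oxy]-9-hydroxy-3,7,7-trimethyldodec-2-en-11-ynoate
Product: 16 methyl (2E,6S)-6-[(tert-butyldimethylsilyl)oxy]-3,7,7-trimethyl-9-oxododeca-2,10,11-trienoate (allenyl ketone), via propargyl ketone 15 (not isolated)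
Conditions: Dess–Martin periodinane, CH2Cl2, 0 °C; then Et3N (0.2 equiv), CH2Cl2, 0 °C
Reagents that add atoms: none
Why: Dess–Martin oxidation followed by amine-mediated propargyl-to-allenyl prototropic isomerisation, driven by conjugation with the new ketone; the carbinol stereocentre is erased.

**Step 8**
Reactants: 16 methyl (2E,6S)-6-[(tert-butyldimethylsilyl)oxy]-3,7,7-trimethyl-9-oxododeca-2,10,11-trienoate
Product: 18 methyl 3β,6-bis[(tert-butyldimethylsilyl)oxy]drima-6,8(12)-dien-11-oate (5α-H, 9α-H, 10β-CH3), via silyloxy vinylallene 17 (not isolated)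
Conditions: TBSOTf, Et3N, CH2Cl2, −78 → 0 °C; pentane, filtration, concentration; then PhMe (0.01 M), BHT, 110 °C
Reagents that add atoms: tert-butyldimethylsilyl trifluoromethanesulfonate, CC(C)(C)[Si](C)(C)OS(=O)(=O)C(F)(F)F
Why: Soft enolisation of 16 can only take place toward C5 and gives the (Z)-2-silyloxy vinylallene 17, whose diene C5=C6(OTBS)–C7=C8 (the second allene bond C8=C12 stays behind as the exocyclic methylene) adds thermally to the tethered (E)-enoate C9=C10 in a concerted, asynchronous intramolecular Diels–Alder reaction; the closest known reaction types are the intramolecular [4+2] cycloadditions of vinylallenes and of 2-silyloxy-1,3,9-decatrienoates. The nucleophilic enol-ether carbon C5 bonds to the enoate β-carbon C10 and C8 bonds to C9, so that ring B closes as the cyclohexene of the [4+2] event (C5–C6–C7–C8–C9–C10) and ring A closes at the same time as the six-membered carbocycle C1–C2–C3–C4–C5–C10 through the four-carbon tether, the C5–C10 bond becoming the ring fusion of a 1,3,9-decatriene cyclisation. C9 and C10 are fixed relative to each other by suprafacial addition to the (E)-enoate (C11 and the C10 methyl cis, both β), C5 relative to C10 by the transition state that holds the tether exo and the ester and the C10 methyl endo (trans fusion, 5α-H), and the absolute sense of all three by C3, whose silyloxy group takes the equatorial position of the chair-like tether and therefore ends as 3β, cis to the C10 methyl. The selectivities needed are trans over cis fusion and one tether face over the other; they should be secured by the outside position of the quaternary C4 on the (Z)-enol ether, the sp-hybridised C8 that has no inside substituent, the endo preference of the ester under the electron-rich silyloxydiene and the equatorial preference of the bulky C3 silyloxy group, while regiochemistry is dictated by the tether and agrees with the polarisation of both partners. The gem-dimethyl group at C4 accelerates ring closure (Thorpe–Ingold effect) and, having no hydrogen, shuts off the [1,5]-hydrogen shift that otherwise consumes vinylallenes, and high dilution suppresses intermolecular cycloaddition.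

**Step 9**
Reactants: 18 methyl 3β,6-bis[(tert-butyldimethylsilyl)oxy]drima-6,8(12)-dien-11-oate
Product: 19 3β,6-bis[(tert-butyldimethylsilyl)oxy]drima-6,8(12)-dien-11-ol
Conditions: i-Bu2AlH, CH2Cl2, −78 → −20 °C; aq. potassium sodium tartrate (KNaC4H4O6)
Reagents that add atoms: none
Why: Ester reduction with i-Bu2AlH gives the primary alcohol without attacking the silyl enol ether or the silyl ether and, being non-basic at low temperature, should not epimerise C9.

**Step 10**
Reactants: 19 3β,6-bis[(tert-butyldimethylsilyl)oxy]drima-6,8(12)-dien-11-ol; 20 umbelliferone (7-hydroxy-2H-chromen-2-one)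
Product: 21 7-{[3β,6-bis[(tert-butyldimethylsilyl)oxy]drima-6,8(12)-dien-11-yl]oxy}-2H-chromen-2-one
Conditions: PPh3, DIAD, THF, 0 °C → rt
Reagents that add atoms: none
Why: Mitsunobu etherification, in which the acidic phenol is alkylated by the alkoxyphosphonium ion of the primary alcohol in an SN2 reaction at the non-stereogenic C11, so no stereocentre is affected.

**Step 11**
Reactants: 21 7-{[3β,6-bis[(tert-butyldimethylsilyl)oxy]drima-6,8(12)-dien-11-yl]oxy}-2H-chromen-2-one
Product: 23 7-{[3β-[(tert-butyldimethylsilyl)oxy]-6β-hydroxydrim-8(12)-en-11-yl]oxy}-2H-chromen-2-one, via 6-oxo ether 22 (not isolated)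
Conditions: n-Bu4NF, AcOH, THF, −78 °C; then NaBH4, MeOH, −78 → 0 °C
Reagents that add atoms: none
Why: Fluoride cleavage of the dienol silyl ether in the presence of AcOH protonates the dienolate kinetically at the α-carbon C7 (deconjugative protonation), keeping C8=C12 exocyclic, and NaBH4 then attacks the C6 ketone from the α face, away from the axial C4β and C10 methyl groups, to set the axial 6β-alcohol (substrate-controlled ketone reduction).

**Step 12**
Reactants: 23 7-{[3β-[(tert-butyldimethylsilyl)oxy]-6β-hydroxydrim-8(12)-en-11-yl]oxy}-2H-chromen-2-one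
Product: 24 7-{[6β-acetoxy-3β-[(tert-butyldimethylsilyl)oxy]drim-8(12)-en-11-yl]oxy}-2H-chromen-2-one
Conditions: Ac2O, DMAP, Et3N, CH2Cl2, 40 °C
Reagents that add atoms: acetic anhydride, CC(=O)OC(C)=O
Why: DMAP-catalysed acyl transfer through the N-acetylpyridinium ion should acetylate the hindered axial 6β-alcohol, the only free hydroxyl group, with retention of configuration.

**Step 13**
Reactants: 24 7-{[6β-acetoxy-3β-[(tert-butyldimethylsilyl)oxy]drim-8(12)-en-11-yl]oxy}-2H-chromen-2-one
Product: 25 7-{[(3S,5R,6R,9S,10R)-6-acetoxy-3-hydroxydrim-8(12)-en-11-yl]oxy}-2H-chromen-2-one (6β-OAc, 3β-OH; target)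
Conditions: HF·pyridine, pyridine, THF, 0 °C → rt
Reagents that add atoms: none
Why: Fluoride-mediated cleavage of the secondary silyl ether under buffered, non-basic conditions should spare the acetate, the coumarin lactone and the exocyclic alkene.

**Compound list**
1 | methyl geranate, methyl (2E)-3,7-dimethylocta-2,6-dienoate | CC(C)=CCC/C(C)=C/C(=O)OC | starting material
2 | methyl (2E)-5-(5,5-dimethyl-1,2,4-trioxolan-3-yl)-3-methylpent-2-enoate (secondary ozonide) | CC1(C)OOC(CC/C(C)=C/C(=O)OC)O1 | intermediate
3 | methyl (2E)-3-methyl-6-oxohex-2-enoate | O=CCC/C(C)=C/C(=O)OC | intermediate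
4 | 3-methylbuta-1,2-diene | CC(C)=C=C | starting material
5 | B-(3-methylbut-2-enyl)diisopinocampheylborane, isopinocampheyl groups from (−)-α-pinene | CC(C)=CCB([C@H]1C[C@H]2C[C@@H]([C@@H]1C)C2(C)C)[C@H]1C[C@H]2C[C@@H]([C@@H]1C)C2(C)C | intermediate
6 | diisopinocampheylborinate ester of 7 | C=CC(C)(C)[C@@H](OB([C@H]1C[C@H]2C[C@@H]([C@@H]1C)C2(C)C)[C@H]1C[C@H]2C[C@@H]([C@@H]1C)C2(C)C)CC/C(C)=C/C(=O)OC | intermediate
7 | methyl (2E,6S)-6-hydroxy-3,7,7-trimethylnona-2,8-dienoate | C=CC(C)(C)[C@@H](O)CC/C(C)=C/C(=O)OC | intermediate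
8 | methyl (2E,6S)-6-[(tert-butyldimethylsilyl)oxy]-3,7,7-trimethylnona-2,8-dienoate | C=CC(C)(C)[C@@H](O[Si](C)(C)C(C)(C)C)CC/C(C)=C/C(=O)OC | intermediate
9 | methyl (2E,6S)-9-(9-borabicyclo[3.3.1]nonan-9-yl)-6-[(tert-butyldimethylsilyl)oxy]-3,7,7-trimethylnon-2-enoate | B1(CCC(C)(C)[C@@H](O[Si](C)(C)C(C)(C)C)CC/C(C)=C/C(=O)OC)C2CCCC1CCC2 | intermediate
10 | methyl (2E,6S)-6-[(tert-butyldimethylsilyl)oxy]-9-hydroxy-3,7,7-trimethylnon-2-enoate | OCCC(C)(C)[C@@H](O[Si](C)(C)C(C)(C)C)CC/C(C)=C/C(=O)OC | intermediate
11 | methyl (2E,6S)-6-[(tert-butyldimethylsilyl)oxy]-3,7,7-trimethyl-9-oxonon-2-enoate | O=CCC(C)(C)[C@@H](O[Si](C)(C)C(C)(C)C)CC/C(C)=C/C(=O)OC | intermediate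
12 | propargyl bromide (3-bromoprop-1-yne) | C#CCBr | starting material
13 | allenylzinc bromide | C=C=C[Zn]Br | intermediate
14 | methyl (2E,6S)-6-[(tert-butyldimethylsilyl)oxy]-9-hydroxy-3,7,7-trimethyldodec-2-en-11-ynoate (C9 epimers) | C#CCC(O)CC(C)(C)[C@@H](O[Si](C)(C)C(C)(C)C)CC/C(C)=C/C(=O)OC | intermediate
15 | methyl (2E,6S)-6-[(tert-butyldimethylsilyl)oxy]-3,7,7-trimethyl-9-oxododec-2-en-11-ynoate | C#CCC(=O)CC(C)(C)[C@@H](O[Si](C)(C)C(C)(C)C)CC/C(C)=C/C(=O)OC | intermediate
16 | methyl (2E,6S)-6-[(tert-butyldimethylsilyl)oxy]-3,7,7-trimethyl-9-oxododeca-2,10,11-trienoate | C=C=CC(=O)CC(C)(C)[C@@H](O[Si](C)(C)C(C)(C)C)CC/C(C)=C/C(=O)OC | intermediate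
17 | methyl (2E,6S,8Z)-6,9-bis[(tert-butyldimethylsilyl)oxy]-3,7,7-trimethyldodeca-2,8,10,11-tetraenoate | C=C=C/C(O[Si](C)(C)C(C)(C)C)=C/C(C)(C)[C@@H](O[Si](C)(C)C(C)(C)C)CC/C(C)=C/C(=O)OC | intermediate
18 | methyl 3β,6-bis[(tert-butyldimethylsilyl)oxy]drima-6,8(12)-dien-11-oate (5α-H, 9α-H, 10β-CH3) | C=C1C=C(O[Si](C)(C)C(C)(C)C)[C@H]2C(C)(C)[C@@H](O[Si](C)(C)C(C)(C)C)CC[C@]2(C)[C@H]1C(=O)OC | intermediate
19 | 3β,6-bis[(tert-butyldimethylsilyl)oxy]drima-6,8(12)-dien-11-ol | C=C1C=C(O[Si](C)(C)C(C)(C)C)[C@H]2C(C)(C)[C@@H](O[Si](C)(C)C(C)(C)C)CC[C@]2(C)[C@H]1CO | intermediate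
20 | umbelliferone (7-hydroxy-2H-chromen-2-one) | O=c1ccc2ccc(O)cc2o1 | starting material
21 | 7-{[3β,6-bis[(tert-butyldimethylsilyl)oxy]drima-6,8(12)-dien-11-yl]oxy}-2H-chromen-2-one | C=C1C=C(O[Si](C)(C)C(C)(C)C)[C@H]2C(C)(C)[C@@H](O[Si](C)(C)C(C)(C)C)CC[C@]2(C)[C@H]1COc1ccc2ccc(=O)oc2c1 | intermediate
22 | 7-{[3β-[(tert-butyldimethylsilyl)oxy]-6-oxodrim-8(12)-en-11-yl]oxy}-2H-chromen-2-one | C=C1CC(=O)[C@H]2C(C)(C)[C@@H](O[Si](C)(C)C(C)(C)C)CC[C@]2(C)[C@H]1COc1ccc2ccc(=O)oc2c1 | intermediate
23 | 7-{[3β-[(tert-butyldimethylsilyl)oxy]-6β-hydroxydrim-8(12)-en-11-yl]oxy}-2H-chromen-2-one | C=C1C[C@@H](O)[C@H]2C(C)(C)[C@@H](O[Si](C)(C)C(C)(C)C)CC[C@]2(C)[C@H]1COc1ccc2ccc(=O)oc2c1 | intermediate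
24 | 7-{[6β-acetoxy-3β-[(tert-butyldimethylsilyl)oxy]drim-8(12)-en-11-yl]oxy}-2H-chromen-2-one | C=C1C[C@@H](OC(C)=O)[C@H]2C(C)(C)[C@@H](O[Si](C)(C)C(C)(C)C)CC[C@]2(C)[C@H]1COc1ccc2ccc(=O)oc2c1 | intermediate
25 | 7-{[(3S,5R,6R,9S,10R)-6-acetoxy-3-hydroxydrim-8(12)-en-11-yl]oxy}-2H-chromen-2-one | C=C1C[C@@H](OC(C)=O)[C@H]2C(C)(C)[C@@H](O)CC[C@]2(C)[C@H]1COc1ccc2ccc(=O)oc2c1 | target

**Totals and risks**
Total step count: 13. Longest linear sequence: 13 steps (from methyl geranate 1 to 25).

Steps most likely to fail:

1. Step 8. The cycloaddition may pass through the exo transition state (cis ring fusion) or use the wrong tether face, and the silyloxy vinylallene may oligomerise or lose its silyl group before ring closure. The fallback sets out from 16 and comes back at 18. It replaces the pericyclic event by a stepwise anionic intramolecular double Michael reaction (LiN(SiMe3)2, THF, −78 → 0 °C, then AcOH at −78 °C). The kinetic C5 enolate adds to the enoate carbon C10 and closes ring A through a lithium-bridged chair with the C3 silyloxy group equatorial; this first closure is reversible, so the trans arrangement can be reached under equilibrium. The ester enolate at C9 then adds to the central allene carbon C8 and closes ring B, and protonation of the dienolate at C7 gives the keto ester methyl 3β-[(tert-butyldimethylsilyl)oxy]-6-oxodrim-8(12)-en-11-oate F1. Treatment of F1 with TBSOTf and Et3N enolises toward C7, the only unhindered and doubly activated α-position, and returns to 18.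

2. Step 11. The exocyclic double bond may migrate into conjugation with the liberated ketone before hydride delivery, the reduction may be slow in the buffered medium, and hydride may attack the coumarin lactone. The fallback sets out from 19 and comes back at 23, moving the unmasking and reduction ahead of the coumarin. Compound 19 is desilylated at the enol ether (n-Bu4NF, AcOH, THF, −78 °C, cold neutral work-up) to 3β-[(tert-butyldimethylsilyl)oxy]-11-hydroxydrim-8(12)-en-6-one F2. With no lactone present, F2 can be reduced at once with LiAlH4 in Et2O at −78 °C (fast, non-equilibrating, α-face attack) to 3β-[(tert-butyldimethylsilyl)oxy]drim-8(12)-ene-6β,11-diol F3. Mitsunobu etherification of F3 with 20 (PPh3, DIAD) should occur only at the primary C11 hydroxyl, the axial 6β-hydroxyl being too hindered, and returns to 23.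

3. Step 10. Displacement at the β-branched C11 carbon may be slow, so that the alkoxyphosphonium ion is consumed by elimination or by side reactions with the hydrazide. The fallback sets out from 19 and comes back at 21 by reversing the polarity of the bond formation: Pd-catalysed C–O cross-coupling of 19 with 7-bromocoumarin (O=c1ccc2ccc(Br)cc2o1; [Pd(allyl)Cl]2, RockPhos, Cs2CO3, PhMe, 90 °C). The alkoxide binds the arylpalladium bromide and reductive elimination forms the aryl–oxygen bond, so no substitution at C11 is needed. This way makes no new compound F0.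

Further compounds
F1 | step 8 | methyl 3β-[(tert-butyldimethylsilyl)oxy]-6-oxodrim-8(12)-en-11-oate | C=C1CC(=O)[C@H]2C(C)(C)[C@@H](O[Si](C)(C)C(C)(C)C)CC[C@]2(C)[C@H]1C(=O)OC
F2 | step 11 | 3β-[(tert-butyldimethylsilyl)oxy]-11-hydroxydrim-8(12)-en-6-one | C=C1CC(=O)[C@H]2C(C)(C)[C@@H](O[Si](C)(C)C(C)(C)C)CC[C@]2(C)[C@H]1CO
F3 | step 11 | 3β-[(tert-butyldimethylsilyl)oxy]drim-8(12)-ene-6β,11-diol | C=C1C[C@@H](O)[C@H]2C(C)(C)[C@@H](O[Si](C)(C)C(C)(C)C)CC[C@]2(C)[C@H]1CO
F0 | step 10 | none | none
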